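The route rests on cutting two bonds of the alcohol half, C1'–C8a' and C4'–C4a', and delivering the benzene bond C4a'–C8a' as an aryne. The feature exploited is the place of that bond in the ring system: its two carbons carry C1' and C4', and the adjacent C8' carries O-8', which ketal carbon C1 and the furan-ring oxygen join to C1'. The aryne is therefore held over a (1'Z,3'E)-dienyl bis-enol ether, and one fluoride-triggered intramolecular Diels–Alder reaction closes the carbocycle and the 1,3-dioxane and sets C1' and C4'. The precursor is an enantiopure aryl ketal of a 2H-naphtho[1,8-bc]furan bearing the exocyclic diene and a 2-silylaryl triflate.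

Key step: step 18

Remark on numbering: each half is numbered as a naphthalene. Ketone half: C1 (ketal carbon), C2, C3, C4 (ketone), C4a, C5 (OH), C6 (Cl), C7, C8 (bonded to C1'), C8a. Alcohol half: C1' (quaternary), C2', C3', C4' (carbinol), C4a', C5' (OH), C6' (Cl), C7', C8' (bears O-8'), C8a'. O-1 is the ring oxygen between C1 and C1'.

Remark on the aryne precursor (structural correction): silicon is placed on C4a' and the triflate on C8a'. With silicon on C8a', the free phenol needed for ketal formation would be a 3-hydroxy-2-silylaryl triflate, which on deprotonation shifts silicon from carbon to oxygen and expels triflate. The transposed arrangement gives the same aryne.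

Remark on the diene: the acid-labile (1'Z,3'E)-diene is assembled last, from a (Z)-bromomethylidene ketal and an (E)-alkenylboronate, so that each alkene geometry comes from a stereospecific step.

Assumptions: 5-chloro-2,4-dihydroxybenzaldehyde is taken as a catalogue compound. The single stereocentre of the ketal (C1) is obtained by chromatographic resolution, and every other stereocentre derives from it.

Step 1
Reactants: 1 5-chloro-2,4-dihydroxybenzaldehyde
Product: 2 5-chloro-2-hydroxy-4-(methoxymethoxy)benzaldehyde
Conditions: MOMCl (1.1 equiv), i-Pr2NEt, CH2Cl2, 0 °C → rt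
Reagents that add atoms: chloromethyl methyl ether, COCCl
Why: Williamson-type O-alkylation; the 4-OH para to the formyl group is the more acidic, unchelated phenol, whereas the 2-OH is held in a hydrogen bond to the aldehyde.

Step 2
Reactants: 2 5-chloro-2-hydroxy-4-(methoxymethoxy)benzaldehyde
Product: 3 3-bromo-5-chloro-2-hydroxy-4-(methoxymethoxy)benzaldehyde
Conditions: NBS (1.05 equiv), MeCN, 0 °C → rt
Reagents that add atoms: N-bromosuccinimide, O=C1CCC(=O)N1Br
Why: Electrophilic aromatic bromination at C3, the only free ring position ortho or para to an oxygen donor (ortho to both OH and OMOM).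

Step 3
Reactants: 3 3-bromo-5-chloro-2-hydroxy-4-(methoxymethoxy)benzaldehyde
Product: 5 3-bromo-5-chloro-4-(methoxymethoxy)benzene-1,2-diol, via aryl formate 4 (not isolated)
Conditions: H2O2 (30% aq., 1.2 equiv), NaOH (1.1 equiv), THF/H2O, 0 °C → rt, argon; then NaH2PO4 to pH 6
Reagents that add atoms: hydrogen peroxide, OO
Why: Dakin oxidation of an ortho-hydroxybenzaldehyde: hydroperoxide adds to the aldehyde, the electron-rich aryl group migrates to oxygen and the formate is saponified in the same flask.

Step 4
Reactants: 5 3-bromo-5-chloro-4-(methoxymethoxy)benzene-1,2-diol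
Product: 6 1-bromo-5-chloro-6-(methoxymethoxy)-2,3-bis(trimethylsilyloxy)benzene
Conditions: (Me3Si)2NH (1.5 equiv), THF, 65 °C; evaporation
Reagents that add atoms: hexamethyldisilazane, C[Si](C)(C)N[Si](C)(C)C
Why: O-silylation with hexamethyldisilazane gives only ammonia as by-product, so evaporation should leave the bis-silyl ether ready for metalation.

Step 5
Reactants: 6 1-bromo-5-chloro-6-(methoxymethoxy)-2,3-bis(trimethylsilyloxy)benzene
Product: 10 4-chloro-6-hydroxy-3-(methoxymethoxy)-2-(trimethylsilyl)phenyl trifluoromethanesulfonate, via aryllithium 7 (not isolated), via lithium aryloxide 8 (not isolated), via silyl ether triflate 9 (not isolated)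
Conditions: n-BuLi (1.05 equiv), THF, −100 → −20 °C; Tf2O (1.2 equiv), −78 °C; aq. NaHCO3/MeOH, 0 °C
Reagents that add atoms: trifluoromethanesulfonic anhydride, O=S(=O)(OS(=O)(=O)C(F)(F)F)C(F)(F)F
Why: Bromine–lithium exchange followed by the anionic 1,3 O→C silyl shift (retro-Brook rearrangement) from the only ortho silyloxy group puts silicon on the carbon between the two oxygens and frees exactly that phenoxide for triflation; the other O–SiMe3 bond is hydrolysed on work-up.

Step 6
Reactants: 11 naphthalene-1,5-diol
Product: 13 5-hydroxy-4,4-dimethoxynaphthalen-1(4H)-one, via 4-methoxynaphthalene-1,5-diol 12 (not isolated)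
Conditions: PhI(OAc)2 (2.1 equiv), MeOH, −10 → 0 °C; NaHCO3
Reagents that add atoms: methanol, CO
Why: Oxidative dearomatisation of a phenol by trivalent iodine: after para-methoxylation the electron-richer 4-methoxynaphthol ring is oxidised again, which places the ketal peri to the remaining phenol and the ketone peri to C8.

Step 7
Reactants: 13 5-hydroxy-4,4-dimethoxynaphthalen-1(4H)-one
Product: 14 5-hydroxy-8-iodo-4,4-dimethoxynaphthalen-1(4H)-one
Conditions: NIS (1.05 equiv), MeCN, 0 °C → rt, dark
Reagents that add atoms: N-iodosuccinimide, O=C1CCC(=O)N1I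
Why: Electrophilic aromatic iodination para to the free phenol (C8), the usual preference of N-halosuccinimides; the dienone ring is electron-poor and should stay untouched.

Step 8
Reactants: 14 5-hydroxy-8-iodo-4,4-dimethoxynaphthalen-1(4H)-one
Product: 15 6-chloro-5-hydroxy-8-iodo-4,4-dimethoxynaphthalen-1(4H)-one
Conditions: NCS (1.05 equiv), i-Pr2NH (10 mol%), CH2Cl2, 0 °C → rt
Reagents that add atoms: N-chlorosuccinimide, O=C1CCC(=O)N1Cl
Why: Electrophilic aromatic chlorination (amine-catalysed, ortho to OH) at C6, the only position still activated by the phenol.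

Step 9
Reactants: 15 6-chloro-5-hydroxy-8-iodo-4,4-dimethoxynaphthalen-1(4H)-one
Product: 16 6-chloro-8-iodo-4,4-dimethoxy-5-(methoxymethoxy)naphthalen-1(4H)-one
Conditions: MOMCl (1.5 equiv), i-Pr2NEt, CH2Cl2, 0 °C → rt
Reagents that add atoms: chloromethyl methyl ether, COCCl
Why: Williamson-type MOM protection masks the phenol for the later base- and fluoride-mediated steps.

Step 10
Reactants: 16 6-chloro-8-iodo-4,4-dimethoxy-5-(methoxymethoxy)naphthalen-1(4H)-one; 17 ethynyltrimethylsilane
Product: 18 6-chloro-4,4-dimethoxy-5-(methoxymethoxy)-8-[(trimethylsilyl)ethynyl]naphthalen-1(4H)-one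
Conditions: Pd(PPh3)2Cl2 (3 mol%), CuI (5 mol%), Et3N, THF, rt
Reagents that add atoms: none
Why: Sonogashira coupling; the aryl iodide reacts in preference to the aryl chloride, and a tertiary amine base spares the enone.

Step 11
Reactants: 18 6-chloro-4,4-dimethoxy-5-(methoxymethoxy)-8-[(trimethylsilyl)ethynyl]naphthalen-1(4H)-one
Product: 19 8-(bromoethynyl)-6-chloro-4,4-dimethoxy-5-(methoxymethoxy)naphthalen-1(4H)-one
Conditions: NBS (1.1 equiv), AgNO3 (10 mol%), acetone, rt, dark
Reagents that add atoms: N-bromosuccinimide, O=C1CCC(=O)N1Br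
Why: Silver-catalysed desilylative bromination of a silylalkyne gives the 1-bromoalkyne directly and avoids methanolic base on the dienone ketal.

Step 12
Reactants: 20 (4-methoxyphenyl)methanol; 21 trichloroethene
Product: 23 1-({[(E)-1,2-dichloroethenyl]oxy}methyl)-4-methoxybenzene, via dichloroethyne 22 (not isolated)
Conditions: KH (1.1 equiv), THF, 0 °C; then 21, −50 °C → rt
Reagents that add atoms: none
Why: Alkoxide-induced dehydrochlorination of trichloroethene gives dichloroethyne, to which the alkoxide adds anti (base-mediated synthesis of 1,2-dichlorovinyl ethers).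

Step 13
Reactants: 23 1-({[(E)-1,2-dichloroethenyl]oxy}methyl)-4-methoxybenzene
Product: 26 1-[(ethynyloxy)methyl]-4-methoxybenzene, via chloroalkynyl ether 24 (not isolated), via lithium acetylide 25 (not isolated)
Conditions: n-BuLi (2.2 equiv), Et2O, −78 → −40 °C; MeOH, −78 °C; used cold at once
Reagents that add atoms: none
Why: Dehydrochlorination to the chloroalkynyl ether, chlorine–lithium exchange and protonation give the alkoxyacetylene, which is kept cold because benzyl alkynyl ethers rearrange on warming.

Step 14
Reactants: 26 1-[(ethynyloxy)methyl]-4-methoxybenzene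
Product: 27 2-{(E)-2-[(4-methoxybenzyl)oxy]ethenyl}-4,4,5,5-tetramethyl-1,3,2-dioxaborolane
Conditions: pinacolborane (1.2 equiv), Cp2Zr(H)Cl (5 mol%), Et3N (10 mol%), CH2Cl2, 0 °C → rt
Reagents that add atoms: pinacolborane, [H]B1OC(C)(C)C(C)(C)O1
Why: Zirconocene hydride-catalysed syn hydroboration of a terminal alkyne puts boron on the terminal carbon and so fixes the (E) geometry of the later C3'=C4' enol ether.

Step 15
Reactants: 19 8-(bromoethynyl)-6-chloro-4,4-dimethoxy-5-(methoxymethoxy)naphthalen-1(4H)-one; 10 4-chloro-6-hydroxy-3-(methoxymethoxy)-2-(trimethylsilyl)phenyl trifluoromethanesulfonate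
Product: 28 racemic (Z)-bromomethylidene aryl ketal (C1 aryloxy 2H-naphtho[1,8-bc]furan)
Conditions: (Ph3P)AuNTf2 (5 mol%), 2,6-di-tert-butylpyridine (10 mol%), 4 Å MS, CH2Cl2, 0 °C → rt
Reagents that add atoms: none
Why: Proposed new method: monovalent gold activates the bromoalkyne, the neighbouring ketone oxygen attacks C1' anti to gold in a 5-exo-dig mode (bromine polarises the π-complex so that the nucleophile enters at the carbon remote from halogen, as in gold-catalysed hydration and O–H additions to 1-haloalkynes), the cyclic oxocarbenium ion at C1 is captured by phenol 10, and protodeauration with retention leaves bromine cis to O-1, i.e. the (Z)-bromomethylidene ketal, racemic at C1; closest known reaction type: gold- or silver-catalysed carbonyl–alkyne cyclisation of 2-alkynylaryl aldehydes and ketones with capture of the oxocarbenium ion by alcohols.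

Step 16
Reactants: 28 racemic (Z)-bromomethylidene aryl ketal
Product: 29 (R)-configured (Z)-bromomethylidene aryl ketal (R at C1)
Conditions: preparative HPLC, amylose tris(3,5-dimethylphenylcarbamate) stationary phase, heptane/i-PrOH
Reagents that add atoms: none
Why: Resolution on a chiral stationary phase; the ketal is configurationally stable under neutral conditions, and the enantiomer to be carried on would be assigned by anomalous-dispersion X-ray analysis (Br, Cl, S, Si).

Step 17
Reactants: 29 (R)-configured (Z)-bromomethylidene aryl ketal; 27 2-{(E)-2-[(4-methoxybenzyl)oxy]ethenyl}-4,4,5,5-tetramethyl-1,3,2-dioxaborolane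
Product: 30 aryne precursor (S at C1; (1'Z,3'E)-dienyl bis-enol ether; 2-silylaryl triflate)
Conditions: Pd(PPh3)4 (5 mol%), K3PO4 (3 equiv), THF/H2O (10:1), 45 °C; chromatography on Et3N-deactivated silica
Reagents that add atoms: none
Why: Suzuki–Miyaura coupling with retention at both partners should give the (1'Z,3'E)-diene; triphenylphosphine-ligated zerovalent palladium inserts into the vinyl C–Br bond in preference to the hindered aryl triflate, and the C1 descriptor changes from R to S only because carbon replaces bromine.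

Step 18
Reactants: 30 aryne precursor
Product: 32 caged 1,4-dihydronaphthalene cycloadduct, via aryne 31 (not isolated)
Conditions: CsF (3 equiv), MeCN (0.005 M), rt
Reagents that add atoms: none
Why: Fluoride removes the silyl group from C4a' and triflate leaves from C8a'; the two carbons of aryne 31 then add suprafacially to C1' and C4' of the dienyl bis-enol ether in an intramolecular aryne Diels–Alder reaction, probably asynchronous with C1'–C8a' bonding ahead. The closest known reaction type is the intramolecular [4+2] cycloaddition of arynes, made from 2-silylaryl triflates and fluoride, with tethered acyclic 1,3-dienes. The 1,3-dioxane closes as the tether ring through the new C1'–C8a' bond (the O-8'–C1–O-1 chain ends on diene terminus C1'), and the carbocycle closes as the cycloadduct ring through C4'–C4a'. C1' is set by the C1 stereocentre, because the aryne hangs from O-8' and can reach only the diene face on that side; C4' follows from suprafacial addition to the (1'Z,3'E)-diene, in which C8 and the PMB oxygen are both outside substituents and therefore end cis. The step needs [4+2] addition to win over [2+2] addition to either enol ether, ene reaction and intermolecular capture; the short tether that holds both aryne carbons over the diene termini, the small inside substituent (only O-1) that keeps the s-cis conformer within reach, the electron-rich diene and high dilution are meant to secure this.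

Step 19
Reactants: 32 caged 1,4-dihydronaphthalene cycloadduct
Product: 33 caged enone (C4 ketone)
Conditions: PPTS (0.2 equiv), acetone/H2O (10:1), rt
Reagents that add atoms: water, O
Why: Acid-catalysed ketal hydrolysis; the acyclic allylic and benzylic dimethyl ketal ionises far more readily than the bridged aryl ketal at C1 or the MOM ethers.

Step 20
Reactants: 33 caged enone
Product: 34 C2'–C3' epoxide of the caged enone
Conditions: DMDO (acetone solution, 3 equiv), CH2Cl2, 0 °C → rt
Reagents that add atoms: dimethyldioxirane, CC1(C)OO1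
Why: Electrophilic (Prilezhaev-type) epoxidation with dimethyldioxirane leaves the electron-poor enone alone and should enter C2'=C3' on the convex face that carries O-1, anti to the C4' PMB ether and to the C1'–C8 aryl bond, which sets C2' and C3'.

Step 21
Reactants: 34 C2'–C3' epoxide of the caged enone
Product: 35 bis-epoxide (C2–C3 epoxy ketone)
Conditions: t-BuOOH (decane solution, 3 equiv), DBU (1.2 equiv), CH2Cl2, 0 °C
Reagents that add atoms: tert-butyl hydroperoxide, CC(C)(C)OO
Why: Weitz–Scheffer nucleophilic epoxidation; the peroxide anion should add to C2 on the convex face of the cage (the side of O-1, anti to the aryloxy bridge) and close on C3, which sets C2 and C3.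

Step 22
Reactants: 35 bis-epoxide
Product: 36 bis-epoxide with free C4' hydroxyl
Conditions: DDQ (1.5 equiv), CH2Cl2/pH 7 phosphate buffer (10:1), 0 °C → rt
Reagents that add atoms: none
Why: Oxidative cleavage of the PMB ether by DDQ (hydride abstraction, then hydrolysis of the oxocarbenium ion) under buffered neutral conditions, done while both phenols are still masked against quinone formation.

Step 23
Reactants: 36 bis-epoxide with free C4' hydroxyl
Product: 38 target CNP0289684.3, via tris(trimethylsilyl) ether 37 (not isolated)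
Conditions: TMSOTf (6 equiv), 2,2′-bipyridyl (9 equiv), MeCN, 0 °C → rt; then H2O
Reagents that add atoms: none
Why: The silyl triflate–bipyridyl complex exchanges aryl MOM ethers into aryl silyl ethers without protic acid, and water then frees the phenols (and the transiently silylated C4' hydroxyl), which spares the two epoxides and the ortho-hydroxybenzylic alcohol.

Compound list

1 | 5-chloro-2,4-dihydroxybenzaldehyde | O=Cc1cc(Cl)c(O)cc1O | starting material
2 | 5-chloro-2-hydroxy-4-(methoxymethoxy)benzaldehyde | O=Cc1cc(Cl)c(OCOC)cc1O | intermediate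
3 | 3-bromo-5-chloro-2-hydroxy-4-(methoxymethoxy)benzaldehyde | O=Cc1cc(Cl)c(OCOC)c(Br)c1O | intermediate
4 | 3-bromo-5-chloro-2-hydroxy-4-(methoxymethoxy)phenyl formate | O=COc1cc(Cl)c(OCOC)c(Br)c1O | intermediate (not isolated)
5 | 3-bromo-5-chloro-4-(methoxymethoxy)benzene-1,2-diol | Oc1cc(Cl)c(OCOC)c(Br)c1O | intermediate
6 | 1-bromo-5-chloro-6-(methoxymethoxy)-2,3-bis(trimethylsilyloxy)benzene | C[Si](C)(C)Oc1cc(Cl)c(OCOC)c(Br)c1O[Si](C)(C)C | intermediate
7 | [3-chloro-2-(methoxymethoxy)-5,6-bis(trimethylsilyloxy)phenyl]lithium | [Li]c1c(OCOC)c(Cl)cc(O[Si](C)(C)C)c1O[Si](C)(C)C | intermediate (not isolated)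
8 | lithium 4-chloro-3-(methoxymethoxy)-2-(trimethylsilyl)-6-(trimethylsilyloxy)phenolate | [Li+].[O-]c1c(O[Si](C)(C)C)cc(Cl)c(OCOC)c1[Si](C)(C)C | intermediate (not isolated)
9 | 4-chloro-3-(methoxymethoxy)-2-(trimethylsilyl)-6-(trimethylsilyloxy)phenyl trifluoromethanesulfonate | C[Si](C)(C)Oc1cc(Cl)c(OCOC)c([Si](C)(C)C)c1OS(=O)(=O)C(F)(F)F | intermediate (not isolated)
10 | 4-chloro-6-hydroxy-3-(methoxymethoxy)-2-(trimethylsilyl)phenyl trifluoromethanesulfonate (the hydroxyl becomes O-8'; OTf on C8a', SiMe3 on C4a', OMOM on C5', Cl on C6') | Oc1cc(Cl)c(OCOC)c([Si](C)(C)C)c1OS(=O)(=O)C(F)(F)F | intermediate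
11 | naphthalene-1,5-diol | Oc1cccc2c(O)cccc12 | starting material
12 | 4-methoxynaphthalene-1,5-diol | COc1ccc(O)c2cccc(O)c12 | intermediate (not isolated)
13 | 5-hydroxy-4,4-dimethoxynaphthalen-1(4H)-one | COC1(OC)C=CC(=O)c2cccc(O)c12 | intermediate
14 | 5-hydroxy-8-iodo-4,4-dimethoxynaphthalen-1(4H)-one | COC1(OC)C=CC(=O)c2c(I)ccc(O)c12 | intermediate
15 | 6-chloro-5-hydroxy-8-iodo-4,4-dimethoxynaphthalen-1(4H)-one | COC1(OC)C=CC(=O)c2c(I)cc(Cl)c(O)c12 | intermediate
16 | 6-chloro-8-iodo-4,4-dimethoxy-5-(methoxymethoxy)naphthalen-1(4H)-one | COC1(OC)C=CC(=O)c2c(I)cc(Cl)c(OCOC)c12 | intermediate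
17 | ethynyltrimethylsilane | C#C[Si](C)(C)C | starting material
18 | 6-chloro-4,4-dimethoxy-5-(methoxymethoxy)-8-[(trimethylsilyl)ethynyl]naphthalen-1(4H)-one | COC1(OC)C=CC(=O)c2c(C#C[Si](C)(C)C)cc(Cl)c(OCOC)c12 | intermediate
19 | 8-(bromoethynyl)-6-chloro-4,4-dimethoxy-5-(methoxymethoxy)naphthalen-1(4H)-one | COC1(OC)C=CC(=O)c2c(C#CBr)cc(Cl)c(OCOC)c12 | intermediate
20 | (4-methoxyphenyl)methanol | COc1ccc(CO)cc1 | starting material
21 | trichloroethene | ClC=C(Cl)Cl | starting material
22 | dichloroethyne | ClC#CCl | intermediate (not isolated)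
23 | 1-({[(E)-1,2-dichloroethenyl]oxy}methyl)-4-methoxybenzene | COc1ccc(CO/C(Cl)=C\Cl)cc1 | intermediate
24 | 1-{[(chloroethynyl)oxy]methyl}-4-methoxybenzene | COc1ccc(COC#CCl)cc1 | intermediate (not isolated)
25 | ({[(4-methoxyphenyl)methyl]oxy}ethynyl)lithium | COc1ccc(COC#C[Li])cc1 | intermediate (not isolated)
26 | 1-[(ethynyloxy)methyl]-4-methoxybenzene | COc1ccc(COC#C)cc1 | intermediate
27 | 2-{(E)-2-[(4-methoxybenzyl)oxy]ethenyl}-4,4,5,5-tetramethyl-1,3,2-dioxaborolane | COc1ccc(CO/C=C/B2OC(C)(C)C(C)(C)O2)cc1 | intermediate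
28 | racemic bromo ketal: 2H-naphtho[1,8-bc]furan in which C1 carries O-1 and O-8' of a 5-chloro-4-(methoxymethoxy)-2-(triflyloxy)-3-(trimethylsilyl)phenoxy group, C1' bears an exocyclic (Z)-CHBr (Br cis to O-1), with C2=C3, C4(OMe)2, C5 OMOM, C6 Cl | COC1(OC)c2c(OCOC)c(Cl)cc3c2C(Oc4cc(Cl)c(OCOC)c([Si](C)(C)C)c4OS(=O)(=O)C(F)(F)F)(O/C3=C\Br)C=C1 | intermediate
29 | (R)-enantiomer of 28 (R at C1) | COC1(OC)c2c(OCOC)c(Cl)cc3c2[C@](Oc4cc(Cl)c(OCOC)c([Si](C)(C)C)c4OS(=O)(=O)C(F)(F)F)(O/C3=C\Br)C=C1 | intermediate
30 | aryne precursor: as 29 with Br replaced by (E)-CH=CH–OPMB, i.e. O-1–C1'=C2'–C3'=C4'–OPMB with (1'Z,3'E) geometry; same spatial arrangement at C1, descriptor S | COC1(OC)c2c(OCOC)c(Cl)cc3c2[C@](Oc4cc(Cl)c(OCOC)c([Si](C)(C)C)c4OS(=O)(=O)C(F)(F)F)(O/C3=C\C=C\OCc2ccc(OC)cc2)C=C1 | intermediate (key-step precursor)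
31 | aryne from 30 (C4a'≡C8a'), C1 configuration unchanged | COC1(OC)c2c(OCOC)c(Cl)cc3c2[C@](OC4=CC(Cl)=C(OCOC)C#C4)(O/C3=C\C=C\OCc2ccc(OC)cc2)C=C1 | intermediate (not isolated)
32 | caged 1,4-dihydronaphthalene: new bonds C1'–C8a' and C4'–C4a'; 1,3-dioxane C1–O-8'–C8'–C8a'–C1'–O-1; C2'=C3'; C4'–OPMB on the face of the new ring that carries C8, O-1 on the opposite face; C2=C3, C4(OMe)2, two OMOM, two Cl; C1 as in 30 | COC1(OC)c2c(OCOC)c(Cl)cc3c2[C@@]2(Oc4cc(Cl)c(OCOC)c5c4[C@]3(O2)C=C[C@H]5OCc4ccc(OC)cc4)C=C1 | intermediate (key-step product)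
33 | caged enone: as 32 with C4 ketone | O=C1c2c(OCOC)c(Cl)cc3c2[C@@]2(Oc4cc(Cl)c(OCOC)c5c4[C@]3(O2)C=C[C@H]5OCc4ccc(OC)cc4)C=C1 | intermediate
34 | as 33 with C2'–C3' epoxide on the face of O-1, trans to the C4' PMB ether | O=C1c2c(OCOC)c(Cl)cc3c2[C@@]2(Oc4cc(Cl)c(OCOC)c5c4[C@]3(O2)[C@@H]2O[C@@H]2[C@H]5OCc4ccc(OC)cc4)C=C1 | intermediate
35 | as 34 with C2–C3 epoxide on the face of O-1, trans to O-8' | O=C1c2c(OCOC)c(Cl)cc3c2[C@@]2(Oc4cc(Cl)c(OCOC)c5c4[C@]3(O2)[C@@H]2O[C@@H]2[C@H]5OCc4ccc(OC)cc4)[C@@H]2O[C@H]12 | intermediate
36 | as 35 with free C4' hydroxyl (two OMOM kept) | O=C1c2c(OCOC)c(Cl)cc3c2[C@@]2(Oc4cc(Cl)c(OCOC)c5c4[C@]3(O2)[C@@H]2O[C@@H]2[C@H]5O)[C@@H]2O[C@H]12 | intermediate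
37 | tris(trimethylsilyl) ether of the target (C5, C5' and C4' oxygens) | O=C1c2c(O[Si](C)(C)C)c(Cl)cc3c2[C@@]2(Oc4cc(Cl)c(O[Si](C)(C)C)c5c4[C@]3(O2)[C@@H]2O[C@@H]2[C@H]5O[Si](C)(C)C)[C@@H]2O[C@H]12 | intermediate (not isolated)
38 | CNP0289684.3 | O=C1c2c(O)c(Cl)cc3c2[C@@]2(Oc4cc(Cl)c(O)c5c4[C@]3(O2)[C@@H]2O[C@@H]2[C@H]5O)[C@@H]2O[C@H]12 | target

Total step count: 23. Longest linear sequence: 15 steps (from 11 through steps 6–11 and 15–23).

Steps most likely to fail

Step 15. The ketone oxygen may close 6-endo onto the bromine-bearing alkyne carbon, gold may shift bromine to give a vinylidene, or the phenol may add directly to the activated alkyne; each drains the 5-exo oxocarbenium ion. The fallback uses known reactions only and sets out from 19. Luche reduction (NaBH4, CeCl3·7H2O, MeOH, −40 °C) would give allylic alcohol F1. Catalytic KOt-Bu in THF at 0 °C should close the alkoxide onto the bromoalkyne by anti 5-exo-dig addition to give (Z)-bromomethylidene cyclic ether F2. Radical bromination of the allylic, benzylic, α-oxygenated C1–H (NBS, AIBN, solid K2CO3, PhCF3, 60 °C) would give α-bromo ether F3. Silver-promoted substitution of the bromide by phenol 10 (Ag2CO3, CH2Cl2, −40 °C, Koenigs–Knorr type) should then return the route at 28.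

Step 18. The aryne may fail to span the (1'Z)-diene and be lost to [2+2] addition across an enol ether, to an ene reaction or to protonation, and fluoride may attack the sulfonate sulfur instead of silicon. The fallback removes the tether and sets out from 19. Sodium methoxide in methanol at 0 °C (hemiketal alkoxide, anti 5-exo-dig addition to the bromoalkyne) would give methyl ketal bromide F4. Suzuki–Miyaura coupling with 27 under the conditions of step 17 would give methyl ketal diene F5. An intermolecular aryne Diels–Alder reaction of F5 with the aryne released from 9 (step 5 without the hydrolytic work-up; CsF, MeCN) would give, after loss of the O-silyl group, adduct phenol F6. The regiochemistry of this addition is not controlled, and only the isomer with C1' on C8a' can continue. PPTS in CH2Cl2 over 4 Å MS should exchange the C1 methoxy group for the phenol oxygen and close the 1,3-dioxane to racemic cage F7. Resolution of F7 on the stationary phase of step 16 returns the route at 32.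

Step 7. Iodination may occur at C6 (ortho) as well as at C8 (para), because the peri carbonyl crowds C8; the regioisomers would carry the wrong halogen pattern after step 8. The fallback reverses the order of the halogenations and sets out from 13. Amine-directed ortho-chlorination (NCS, 2,2,6,6-tetramethylpiperidine (10 mol%), toluene, 0 °C; the N-chloroamine is delivered through a hydrogen bond to the phenol) would give 6-chloro-5-hydroxy-4,4-dimethoxynaphthalen-1(4H)-one F8. Iodination with NIS can then occur only at C8 and returns the route at 15.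

Further compounds

F1 | step 15 | rac-8-(bromoethynyl)-6-chloro-4,4-dimethoxy-5-(methoxymethoxy)-1,4-dihydronaphthalen-1-ol | COC1(OC)C=CC(O)c2c(C#CBr)cc(Cl)c(OCOC)c12
F2 | step 15 | rac-(Z)-bromomethylidene cyclic ether (28 with H in place of the aryloxy group at C1) | COC1(OC)c2c(OCOC)c(Cl)cc3c2C(O/C3=C\Br)C=C1
F3 | step 15 | rac-C1 bromide of F2 (α-bromo ether) | COC1(OC)c2c(OCOC)c(Cl)cc3c2C(Br)(O/C3=C\Br)C=C1
F4 | step 18 | rac-methyl ketal bromide (28 with OMe in place of the aryloxy group) | COC1(OC)c2c(OCOC)c(Cl)cc3c2C(OC)(O/C3=C\Br)C=C1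
F5 | step 18 | rac-methyl ketal (1'Z,3'E)-diene (30 with OMe in place of the aryloxy group) | COC1(OC)c2c(OCOC)c(Cl)cc3c2C(OC)(O/C3=C\C=C\OCc2ccc(OC)cc2)C=C1
F6 | step 18 | adduct phenol (racemic; C1'–C8a' and C4'–C4a' formed, C8 and OPMB cis, free C8' hydroxyl, C1 still a methyl ketal) | COC1(OC)c2c(OCOC)c(Cl)cc3c2C(OC)(OC32C=CC(OCc4ccc(OC)cc4)c4c(OCOC)c(Cl)cc(O)c42)C=C1
F7 | step 18 | racemate of 32 | COC1(OC)c2c(OCOC)c(Cl)cc3c2C2(Oc4cc(Cl)c(OCOC)c5c4C3(O2)C=CC5OCc4ccc(OC)cc4)C=C1
F8 | step 7 | 6-chloro-5-hydroxy-4,4-dimethoxynaphthalen-1(4H)-one | COC1(OC)C=CC(=O)c2ccc(Cl)c(O)c12
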